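Ring labels: A = formyl-bearing arene, B = seven-membered lactone/ether ring, C = second arene, D = 2,2-dimethylpyranone. The target is achiral, so no stereochemistry has to be set.
Cuts, in retrosynthetic order: ring D at C8–C(=O) and O–CMe2 (3-methylbut-2-enoic acid), ring B at the lactone O10–C11 bond, and ring A at three C–C bonds (C3–C4, C4a–C11a, C2–C3).
Enabling feature: round ring A the substituents run OH (C3), CHO (C4), O-aryl (C4a), acyl carbon (C11a), CH3 (C1), H (C2). This is a resorcinol monoaryl ether with one carbon between the two oxygens and the carboxyl carbon para to the OH, the pattern that an alkoxycarbonyl vinylketene and an aryl ynol ether assemble.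
Forward: ring C is bought as 3,4,5-trimethoxytoluene, and its crowded oxygen (later O5) is first tied to a two-carbon alkyne from trichloroethylene, so the tetra-ortho-substituted diaryl ether is never made by joining two arenes.
Ring A is grown on that alkyne (step 9), ring B follows by lactonisation (step 11), the formyl group is unveiled (steps 12 and 13), and ring D is annulated last (step 15).

Key step: step 9

Remark: locants of the tricyclic compounds follow 11H-dibenzo[b,e][1,4]dioxepin-11-one (ring A C1–C4, O5, ring C C6–C9, O10, C11=O). Benzyl diazoacetate is taken as the commercial toluene solution. Compounds 17 and 20 are racemic and their stereocentres disappear again.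

Step 1
Reactants: 1 3,4,5-trimethoxytoluene
Product: 3 2,3,4-trimethoxy-6-methylbenzaldehyde, via aryl iminium salt 2 (not isolated)
Conditions: POCl3, DMF, 0 to 80 °C; then ice-water
Reagents that add atoms: N,N-dimethylformamide CN(C)C=O; water O
Why: Vilsmeier–Haack formylation, in which the chloroiminium ion attacks the electron-rich ring at one of its two equivalent free positions, so a single aldehyde should result after hydrolysis of 2.

Step 2
Reactants: 3 2,3,4-trimethoxy-6-methylbenzaldehyde
Product: 4 2-hydroxy-3,4-dimethoxy-6-methylbenzaldehyde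
Conditions: BCl3, CH2Cl2, −10 to 0 °C; then H2O
Reagents that add atoms: none
Why: Chelation-directed aryl methyl ether cleavage, in which BCl3 binds the formyl oxygen and removes only the methyl group of the neighbouring 2-methoxy group, leaving the 3- and 4-methoxy groups untouched.

Step 3
Reactants: 4 2-hydroxy-3,4-dimethoxy-6-methylbenzaldehyde; 5 trichloroethylene
Product: 6 2-[(E)-1,2-dichlorovinyloxy]-3,4-dimethoxy-6-methylbenzaldehyde
Conditions: K2CO3, DMF, 70 °C
Reagents that add atoms: none
Why: Nucleophilic vinylation by elimination–addition, a reaction type known for salicylaldehydes, in which K2CO3 takes HCl from 5 and the phenoxide adds anti to the resulting dichloroacetylene, so the crowded aryl–O–C bond is made with a slim, linear electrophile.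

Step 4
Reactants: 6 2-[(E)-1,2-dichlorovinyloxy]-3,4-dimethoxy-6-methylbenzaldehyde
Product: 8 2-[(E)-1,2-dichlorovinyloxy]-3,4-dimethoxy-6-methylphenol, via aryl formate 7 (not isolated)
Conditions: 30% H2O2, H2SO4 (cat.), MeOH, 20 °C
Reagents that add atoms: hydrogen peroxide OO
Why: Acid-catalysed Dakin oxidation (Baeyer–Villiger type aryl migration), in which the para-methoxylated, ortho-oxygenated aryl group migrates to oxygen, formate 7 is methanolysed in situ and the electron-poor dichloroalkene should be inert to H2O2.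

Step 5
Reactants: 8 2-[(E)-1,2-dichlorovinyloxy]-3,4-dimethoxy-6-methylphenol
Product: 9 2-(benzyloxy)-3-[(E)-1,2-dichlorovinyloxy]-4,5-dimethoxytoluene
Conditions: BnBr, K2CO3, DMF, 20 °C
Reagents that add atoms: benzyl bromide BrCc1ccccc1
Why: Williamson ether synthesis on the only free hydroxyl group, with benzyl chosen because it is removed together with the benzyl ester in step 10.

Step 6
Reactants: 9 2-(benzyloxy)-3-[(E)-1,2-dichlorovinyloxy]-4,5-dimethoxytoluene
Product: 13 tert-butyl({3-[2-(benzyloxy)-5,6-dimethoxy-3-methylphenoxy]prop-2-yn-1-yl}oxy)dimethylsilane, via chloroethynyl ether 10 (not isolated), via lithium aryloxyacetylide 11 (not isolated), via lithium alkoxide 12 (not isolated)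
Conditions: n-BuLi (2.5 equiv), THF, −78 to −40 °C; (CH2O)n, −78 to 20 °C; TBSCl, DMAP (cat.), 20 °C
Reagents that add atoms: paraformaldehyde (as formaldehyde) C=O; tert-butyldimethylsilyl chloride CC(C)(C)[Si](C)(C)Cl
Why: Dichlorovinyl ether route to ynol ethers, in which n-BuLi removes the vinyl proton, LiCl leaves to give 10, chlorine–lithium exchange gives 11, 11 adds to formaldehyde and alkoxide 12 is silylated in the same flask, so the acid-sensitive free propargylic alcohol is never handled.

Step 7
Reactants: 14 benzyl diazoacetate; 15 methacrolein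
Product: 17 benzyl 2-diazo-3-hydroxy-4-methylpent-4-enoate (racemic), via benzyl lithiodiazoacetate 16 (not isolated)
Conditions: LiN(iPr)2, THF, −78 °C; then AcOH
Reagents that add atoms: none
Why: Aldol-type 1,2-addition of a lithiated diazoacetate to an enal, which at low temperature is faster than dipolar cycloaddition to the C=C bond, and the new carbinol centre is racemic and is erased in step 8.

Step 8
Reactants: 17 benzyl 2-diazo-3-hydroxy-4-methylpent-4-enoate
Product: 18 benzyl 2-diazo-4-methyl-3-oxopent-4-enoate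
Conditions: IBX, DMSO, 20 °C, dark
Reagents that add atoms: none
Why: IBX oxidation of an α-diazo-β-hydroxy ester to the α-diazo-β-keto ester, a mild known method that leaves the diazo group and the 1,1-disubstituted alkene alone.

Step 9
Reactants: 13 tert-butyl({3-[2-(benzyloxy)-5,6-dimethoxy-3-methylphenoxy]prop-2-yn-1-yl}oxy)dimethylsilane; 18 benzyl 2-diazo-4-methyl-3-oxopent-4-enoate
Product: 23 benzyl 2-[2-(benzyloxy)-5,6-dimethoxy-3-methylphenoxy]-3-{[(tert-butyldimethylsilyl)oxy]methyl}-4-hydroxy-6-methylbenzoate, via vinylketene 19 (not isolated), via vinylcyclobutenone 20 (not isolated), via dienylketene 21 (not isolated), via cyclohexadienone 22 (not isolated)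
Conditions: hν (medium-pressure Hg lamp, Pyrex filter), 18 (1.5 equiv, slow addition), ClCH2CH2Cl, 25 °C until 18 is consumed; then toluene, 110 °C
Reagents that add atoms: none
Why: Proposed new method: light expels N2 from 18 and the isopropenyl group shifts to the diazo carbon (Wolff rearrangement) to give the benzyloxycarbonyl vinylketene 19, whose carbonyl carbon is attacked by the silyloxymethyl-bearing alkyne carbon of 13 while its α-carbon bonds to the aryloxy carbon, a [2+2] closure to the four-membered ring of 20. On heating, 20 opens by a conrotatory 4π electrocyclic reaction to dienylketene 21, ring A closes by a disrotatory 6π electrocyclisation (ketene carbon to the isopropenyl CH2) and dienone 22 tautomerises irreversibly to phenol 23. The closest known reaction type is the Danheiser benzannulation of photochemically generated vinylketenes with alkoxy- and siloxyalkynes, and the new elements are the ester on the ketene α-carbon and the aryl group on the ynol ether oxygen. Regiochemistry rests on the polarity of the ynol ether, whose carbon remote from oxygen is the nucleophile and can only attack the ketene carbonyl carbon, so OH, CH2OTBS, O-aryl, CO2Bn, CH3 and H end up in this order round the ring. Chemoselectivity requires that closure at carbon ([2+2]) outruns closure at the ester oxygen (hetero-[4+2] to a pyranone), which should be favoured because an ester C=O, cross-conjugated with its own alkoxy oxygen, is a much poorer oxadiene terminus than the ketone of an acylketene, and slow addition keeps the ketene concentration low. No stereocentre survives, since the quaternary carbon of racemic 20 becomes aromatic, and either sense of ring opening is tolerable because the opening is reversible and only the isomer with the isopropenyl group turned inward is drained by the 6π step.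

Step 10
Reactants: 23 benzyl 2-[2-(benzyloxy)-5,6-dimethoxy-3-methylphenoxy]-3-{[(tert-butyldimethylsilyl)oxy]methyl}-4-hydroxy-6-methylbenzoate
Product: 24 3-{[(tert-butyldimethylsilyl)oxy]methyl}-4-hydroxy-2-(2-hydroxy-5,6-dimethoxy-3-methylphenoxy)-6-methylbenzoic acid
Conditions: H2 (1 atm), 10% Pd/C, EtOAc, 20 °C
Reagents that add atoms: none
Why: Catalytic hydrogenolysis cleaves both O–CH2Ph bonds (aryl ether and ester) in one operation, which avoids any acyl attack on the doubly ortho-substituted benzoate, while the CH2–OTBS bond on the fully substituted ring A is shielded from the catalyst surface.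

Step 11
Reactants: 24 3-{[(tert-butyldimethylsilyl)oxy]methyl}-4-hydroxy-2-(2-hydroxy-5,6-dimethoxy-3-methylphenoxy)-6-methylbenzoic acid
Product: 25 4-{[(tert-butyldimethylsilyl)oxy]methyl}-3-hydroxy-6,7-dimethoxy-1,9-dimethyl-11H-dibenzo[b,e][1,4]dioxepin-11-one
Conditions: dicyclohexylcarbodiimide, toluene (0.005 M), 20 °C
Reagents that add atoms: none
Why: Carbodiimide lactonisation of a 2-(2-hydroxyaryloxy)benzoic acid, the standard closure of the seven-membered depsidone ring, in which only the ring C hydroxyl can reach the activated acid intramolecularly (the ring A hydroxyl is para to it and the other ring C oxygens are methylated) and dilution suppresses intermolecular esterification.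

Step 12
Reactants: 25 4-{[(tert-butyldimethylsilyl)oxy]methyl}-3-hydroxy-6,7-dimethoxy-1,9-dimethyl-11H-dibenzo[b,e][1,4]dioxepin-11-one
Product: 26 3-hydroxy-4-(hydroxymethyl)-6,7-dimethoxy-1,9-dimethyl-11H-dibenzo[b,e][1,4]dioxepin-11-one
Conditions: HF·pyridine, THF, 0 to 20 °C
Reagents that add atoms: none
Why: Fluoride-induced silyl ether cleavage under mildly acidic conditions, which spare the aryl ester that a basic fluoride source could open.

Step 13
Reactants: 26 3-hydroxy-4-(hydroxymethyl)-6,7-dimethoxy-1,9-dimethyl-11H-dibenzo[b,e][1,4]dioxepin-11-one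
Product: 27 3-hydroxy-6,7-dimethoxy-1,9-dimethyl-11-oxo-11H-dibenzo[b,e][1,4]dioxepine-4-carbaldehyde
Conditions: activated MnO2, CH2Cl2, 20 °C
Reagents that add atoms: none
Why: MnO2 oxidation of a benzylic (salicyl) alcohol stops at the aldehyde, and it is placed before the demethylation because a free catechol would be oxidised to the quinone.

Step 14
Reactants: 27 3-hydroxy-6,7-dimethoxy-1,9-dimethyl-11-oxo-11H-dibenzo[b,e][1,4]dioxepine-4-carbaldehyde
Product: 28 3,6,7-trihydroxy-1,9-dimethyl-11-oxo-11H-dibenzo[b,e][1,4]dioxepine-4-carbaldehyde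
Conditions: BBr3 (4 equiv), CH2Cl2, −78 to 0 °C; then H2O
Reagents that add atoms: none
Why: BBr3 cleavage of aryl methyl ethers, in which the vicinal dimethoxy unit is taken off through a cyclic borate while the chelated formyl group and the lactone should tolerate the reagent at low temperature, as is usual in depsidone deprotections.

Step 15
Reactants: 28 3,6,7-trihydroxy-1,9-dimethyl-11-oxo-11H-dibenzo[b,e][1,4]dioxepine-4-carbaldehyde; 29 3-methylbut-2-enoic acid
Product: 31 CNP0271978.0 (depsidone with 3-OH, 4-CHO and 1-CH3 on ring A, 6-OH and 9-CH3 on ring C, and a 2,2-dimethyl-2,3-dihydropyran-4-one fused through O at C7 and C=O at C8), via aryl enone 30 (not isolated)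
Conditions: 7.7 wt% P2O5 in MeSO3H (Eaton's reagent), 60 °C
Reagents that add atoms: none
Why: Known one-pot 2,2-dimethylchroman-4-one annulation of phenols, namely Friedel–Crafts acylation at C8, the only free position of ring C (ortho to the 7-OH, para to O5, ring A being deactivated by formyl and lactone carbonyl), followed by 6-endo-trig oxa-Michael closure of the 7-OH onto enone 30.

Compound list
1 | 3,4,5-trimethoxytoluene | COc1cc(C)cc(OC)c1OC | starting material
2 | dimethyl[(2,3,4-trimethoxy-6-methylphenyl)methylidene]ammonium dichlorophosphate (not isolated) | C[N+](C)=Cc1c(C)cc(OC)c(OC)c1OC.[O-]P(=O)(Cl)Cl | intermediate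
3 | 2,3,4-trimethoxy-6-methylbenzaldehyde | COc1cc(C)c(C=O)c(OC)c1OC | intermediate
4 | 2-hydroxy-3,4-dimethoxy-6-methylbenzaldehyde | COc1cc(C)c(C=O)c(O)c1OC | intermediate
5 | trichloroethylene | ClC=C(Cl)Cl | starting material
6 | 2-[(E)-1,2-dichlorovinyloxy]-3,4-dimethoxy-6-methylbenzaldehyde | COc1cc(C)c(C=O)c(O/C(Cl)=C\Cl)c1OC | intermediate
7 | 2-[(E)-1,2-dichlorovinyloxy]-3,4-dimethoxy-6-methylphenyl formate (not isolated) | COc1cc(C)c(OC=O)c(O/C(Cl)=C\Cl)c1OC | intermediate
8 | 2-[(E)-1,2-dichlorovinyloxy]-3,4-dimethoxy-6-methylphenol | COc1cc(C)c(O)c(O/C(Cl)=C\Cl)c1OC | intermediate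
9 | 2-(benzyloxy)-3-[(E)-1,2-dichlorovinyloxy]-4,5-dimethoxytoluene | COc1cc(C)c(OCc2ccccc2)c(O/C(Cl)=C\Cl)c1OC | intermediate
10 | 2-(benzyloxy)-3-(chloroethynyloxy)-4,5-dimethoxytoluene (not isolated) | ClC#COc1c(OCc2ccccc2)c(C)cc(OC)c1OC | intermediate
11 | lithium [2-(benzyloxy)-5,6-dimethoxy-3-methylphenoxy]acetylide (not isolated) | [Li]C#COc1c(OCc2ccccc2)c(C)cc(OC)c1OC | intermediate
12 | lithium 3-[2-(benzyloxy)-5,6-dimethoxy-3-methylphenoxy]prop-2-yn-1-olate (not isolated) | [Li+].[O-]CC#COc1c(OCc2ccccc2)c(C)cc(OC)c1OC | intermediate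
13 | tert-butyl({3-[2-(benzyloxy)-5,6-dimethoxy-3-methylphenoxy]prop-2-yn-1-yl}oxy)dimethylsilane (ring C aryl ynol ether) | CC(C)(C)[Si](C)(C)OCC#COc1c(OCc2ccccc2)c(C)cc(OC)c1OC | intermediate
14 | benzyl diazoacetate | [N-]=[N+]=CC(=O)OCc1ccccc1 | starting material
15 | methacrolein | CC(=C)C=O | starting material
16 | benzyl lithiodiazoacetate (not isolated) | [Li]C(=[N+]=[N-])C(=O)OCc1ccccc1 | intermediate
17 | benzyl 2-diazo-3-hydroxy-4-methylpent-4-enoate (racemic) | CC(=C)C(O)C(=[N+]=[N-])C(=O)OCc1ccccc1 | intermediate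
18 | benzyl 2-diazo-4-methyl-3-oxopent-4-enoate | CC(=C)C(=O)C(=[N+]=[N-])C(=O)OCc1ccccc1 | intermediate
19 | benzyl 3-methyl-2-(oxomethylidene)but-3-enoate (vinylketene, not isolated) | CC(=C)C(=C=O)C(=O)OCc1ccccc1 | intermediate
20 | benzyl 2-[2-(benzyloxy)-5,6-dimethoxy-3-methylphenoxy]-3-{[(tert-butyldimethylsilyl)oxy]methyl}-4-oxo-1-(prop-1-en-2-yl)cyclobut-2-ene-1-carboxylate (racemic, not isolated) | CC(=C)C1(C(=O)OCc2ccccc2)C(=O)C(CO[Si](C)(C)C(C)(C)C)=C1Oc1c(OCc2ccccc2)c(C)cc(OC)c1OC | intermediate
21 | benzyl (2Z)-3-[2-(benzyloxy)-5,6-dimethoxy-3-methylphenoxy]-4-{[(tert-butyldimethylsilyl)oxy]methyl}-5-oxo-2-(prop-1-en-2-yl)penta-2,4-dienoate (dienylketene, not isolated) | O=C=C(CO[Si](C)(C)C(C)(C)C)/C(Oc1c(OCc2ccccc2)c(C)cc(OC)c1OC)=C(\C(C)=C)C(=O)OCc1ccccc1 | intermediate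
22 | cyclohexa-2,4-dien-1-one tautomer of 23 (not isolated) | CC1=C(C(=O)OCc2ccccc2)C(Oc2c(OCc3ccccc3)c(C)cc(OC)c2OC)=C(CO[Si](C)(C)C(C)(C)C)C(=O)C1 | intermediate
23 | benzyl 2-[2-(benzyloxy)-5,6-dimethoxy-3-methylphenoxy]-3-{[(tert-butyldimethylsilyl)oxy]methyl}-4-hydroxy-6-methylbenzoate | Cc1cc(O)c(CO[Si](C)(C)C(C)(C)C)c(Oc2c(OCc3ccccc3)c(C)cc(OC)c2OC)c1C(=O)OCc1ccccc1 | intermediate
24 | 3-{[(tert-butyldimethylsilyl)oxy]methyl}-4-hydroxy-2-(2-hydroxy-5,6-dimethoxy-3-methylphenoxy)-6-methylbenzoic acid | Cc1cc(O)c(CO[Si](C)(C)C(C)(C)C)c(Oc2c(O)c(C)cc(OC)c2OC)c1C(=O)O | intermediate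
25 | 4-{[(tert-butyldimethylsilyl)oxy]methyl}-3-hydroxy-6,7-dimethoxy-1,9-dimethyl-11H-dibenzo[b,e][1,4]dioxepin-11-one | Cc1cc(O)c(CO[Si](C)(C)C(C)(C)C)c2c1C(=O)Oc1c(C)cc(OC)c(OC)c1O2 | intermediate
26 | 3-hydroxy-4-(hydroxymethyl)-6,7-dimethoxy-1,9-dimethyl-11H-dibenzo[b,e][1,4]dioxepin-11-one | Cc1cc(O)c(CO)c2c1C(=O)Oc1c(C)cc(OC)c(OC)c1O2 | intermediate
27 | 3-hydroxy-6,7-dimethoxy-1,9-dimethyl-11-oxo-11H-dibenzo[b,e][1,4]dioxepine-4-carbaldehyde | Cc1cc(O)c(C=O)c2c1C(=O)Oc1c(C)cc(OC)c(OC)c1O2 | intermediate
28 | 3,6,7-trihydroxy-1,9-dimethyl-11-oxo-11H-dibenzo[b,e][1,4]dioxepine-4-carbaldehyde | Cc1cc(O)c(C=O)c2c1C(=O)Oc1c(C)cc(O)c(O)c1O2 | intermediate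
29 | 3-methylbut-2-enoic acid | CC(C)=CC(=O)O | starting material
30 | 3,6,7-trihydroxy-1,9-dimethyl-8-(3-methylbut-2-enoyl)-11-oxo-11H-dibenzo[b,e][1,4]dioxepine-4-carbaldehyde (not isolated) | Cc1cc(O)c(C=O)c2c1C(=O)Oc1c(C)c(C(=O)C=C(C)C)c(O)c(O)c1O2 | intermediate
31 | CNP0271978.0 | Cc1cc(O)c(C=O)c2c1C(=O)Oc1c(C)c3c(c(O)c1O2)OC(C)(C)CC3=O | target

Total step count: 15. Longest linear sequence: 13 (steps 1–6 and 9–15). Steps 7 and 8 form the short second branch.

Steps most likely to fail

1. Step 9.
- What may go wrong in the Wolff stage: the benzyloxy group may migrate instead of the isopropenyl group, or the free carbene may be trapped by the electron-rich alkyne.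
- What may go wrong afterwards: the ketene–alkyne adduct may collapse through the ester oxygen, the very electrophilic ketene may oligomerise, the ynol ether may photodegrade, or left-over ketene may acylate the new phenol.
- Fallback (known chemistry only): it sets out from 9, comes back at 28, gives up the benzannulation and makes the O5–C4a bond by nucleophilic aromatic substitution on a doubly activated aryl fluoride.
- Ring C phenol: n-BuLi converts 9 through 10 into 11 as in step 6. A quench with dilute aqueous HCl gives 2-(benzyloxy)-3-(ethynyloxy)-4,5-dimethoxytoluene F1, which is hydrated by the same acid to 2-(benzyloxy)-5,6-dimethoxy-3-methylphenyl acetate F2. K2CO3 in MeOH then frees 2-(benzyloxy)-5,6-dimethoxy-3-methylphenol F3.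
- Ring A fluoride: purchased 3-fluoro-5-methylanisole is lithiated between F and OMe (n-BuLi, THF, −78 °C) and formylated with DMF to 2-fluoro-6-methoxy-4-methylbenzaldehyde F4. Bromination para to the methoxy group (NBS, MeCN) gives 3-bromo-2-fluoro-6-methoxy-4-methylbenzaldehyde F5. Carbonylation (Pd(OAc)2, dppf, CO, BnOH, Et3N, DMF, 80 °C) gives benzyl 2-fluoro-3-formyl-4-methoxy-6-methylbenzoate F6.
- Union and return: F3 and F6 with K2CO3 in DMF give benzyl 2-[2-(benzyloxy)-5,6-dimethoxy-3-methylphenoxy]-3-formyl-4-methoxy-6-methylbenzoate F7. Hydrogenolysis (H2, 10% Pd/C, EtOAc) gives 3-formyl-2-(2-hydroxy-5,6-dimethoxy-3-methylphenoxy)-4-methoxy-6-methylbenzoic acid F8. Dicyclohexylcarbodiimide closes it to 3,6,7-trimethoxy-1,9-dimethyl-11-oxo-11H-dibenzo[b,e][1,4]dioxepine-4-carbaldehyde F9, and BBr3 removes all three methyl groups to give 28.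

2. Step 15.
- What may go wrong: the hot acid may open the lactone, the protonated formyl group may condense with the electron-rich ring C, C8 may be alkylated by the tertiary cation instead of acylated, or acylation may stop at the phenol oxygens.
- Fallback: it sets out from 27, comes back at 30, and separates C–C bond formation, deprotection and ring closure.
- Sequence: the more robust dimethyl ether 27 is acylated at C8 with 3-methylbut-2-enoyl chloride and AlCl3 in CH2Cl2 at 0 °C to give 3-hydroxy-6,7-dimethoxy-1,9-dimethyl-8-(3-methylbut-2-enoyl)-11-oxo-11H-dibenzo[b,e][1,4]dioxepine-4-carbaldehyde F10. Further cyclialkylation is blocked because both positions ortho to the new ketone are substituted. BBr3 at low temperature then gives 30, which is isolated and closed to 31 by oxa-Michael addition with NaOAc in EtOH.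

3. Step 10.
- What may go wrong: the ring A benzylic C–O bond, activated by the ortho hydroxyl group, may be over-reduced, or the silyl group may be lost on the catalyst, either of which would spoil the lactonisation.
- Fallback: it sets out from 23, comes back at 27, brings the formyl group to its final oxidation level first and replaces hydrogenolysis by a Lewis acid debenzylation.
- Sequence: HF·pyridine gives benzyl 2-[2-(benzyloxy)-5,6-dimethoxy-3-methylphenoxy]-4-hydroxy-3-(hydroxymethyl)-6-methylbenzoate F11. MnO2 gives benzyl 2-[2-(benzyloxy)-5,6-dimethoxy-3-methylphenoxy]-3-formyl-4-hydroxy-6-methylbenzoate F12. BCl3 with pentamethylbenzene in CH2Cl2 at −78 °C removes both benzyl groups to give 3-formyl-4-hydroxy-2-(2-hydroxy-5,6-dimethoxy-3-methylphenoxy)-6-methylbenzoic acid F13. Dicyclohexylcarbodiimide in dilute toluene then closes ring B to 27.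

Further compounds
F1 | step 9 | 2-(benzyloxy)-3-(ethynyloxy)-4,5-dimethoxytoluene | C#COc1c(OCc2ccccc2)c(C)cc(OC)c1OC
F2 | step 9 | 2-(benzyloxy)-5,6-dimethoxy-3-methylphenyl acetate | CC(=O)Oc1c(OCc2ccccc2)c(C)cc(OC)c1OC
F3 | step 9 | 2-(benzyloxy)-5,6-dimethoxy-3-methylphenol | Oc1c(OCc2ccccc2)c(C)cc(OC)c1OC
F4 | step 9 | 2-fluoro-6-methoxy-4-methylbenzaldehyde | COc1cc(C)cc(F)c1C=O
F5 | step 9 | 3-bromo-2-fluoro-6-methoxy-4-methylbenzaldehyde | COc1cc(C)c(Br)c(F)c1C=O
F6 | step 9 | benzyl 2-fluoro-3-formyl-4-methoxy-6-methylbenzoate | COc1cc(C)c(C(=O)OCc2ccccc2)c(F)c1C=O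
F7 | step 9 | benzyl 2-[2-(benzyloxy)-5,6-dimethoxy-3-methylphenoxy]-3-formyl-4-methoxy-6-methylbenzoate | COc1cc(C)c(C(=O)OCc2ccccc2)c(Oc2c(OCc3ccccc3)c(C)cc(OC)c2OC)c1C=O
F8 | step 9 | 3-formyl-2-(2-hydroxy-5,6-dimethoxy-3-methylphenoxy)-4-methoxy-6-methylbenzoic acid | COc1cc(C)c(C(=O)O)c(Oc2c(O)c(C)cc(OC)c2OC)c1C=O
F9 | step 9 | 3,6,7-trimethoxy-1,9-dimethyl-11-oxo-11H-dibenzo[b,e][1,4]dioxepine-4-carbaldehyde | Cc1cc(OC)c(C=O)c2c1C(=O)Oc1c(C)cc(OC)c(OC)c1O2
F10 | step 15 | 3-hydroxy-6,7-dimethoxy-1,9-dimethyl-8-(3-methylbut-2-enoyl)-11-oxo-11H-dibenzo[b,e][1,4]dioxepine-4-carbaldehyde | Cc1cc(O)c(C=O)c2c1C(=O)Oc1c(C)c(C(=O)C=C(C)C)c(OC)c(OC)c1O2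
F11 | step 10 | benzyl 2-[2-(benzyloxy)-5,6-dimethoxy-3-methylphenoxy]-4-hydroxy-3-(hydroxymethyl)-6-methylbenzoate | Cc1cc(O)c(CO)c(Oc2c(OCc3ccccc3)c(C)cc(OC)c2OC)c1C(=O)OCc1ccccc1
F12 | step 10 | benzyl 2-[2-(benzyloxy)-5,6-dimethoxy-3-methylphenoxy]-3-formyl-4-hydroxy-6-methylbenzoate | Cc1cc(O)c(C=O)c(Oc2c(OCc3ccccc3)c(C)cc(OC)c2OC)c1C(=O)OCc1ccccc1
F13 | step 10 | 3-formyl-4-hydroxy-2-(2-hydroxy-5,6-dimethoxy-3-methylphenoxy)-6-methylbenzoic acid | Cc1cc(O)c(C=O)c(Oc2c(O)c(C)cc(OC)c2OC)c1C(=O)O
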